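Ring numbering: C1–C2 are the oxirane carbons (CH3 on C2), C3–C5 are CH2, C6 is CMe2, C7 is CHOBz, C8=C9 carries CO2H on C9, and C10–C11 are CH2.
Enabling feature: C7 and C10 are cis on C8=C9, while H-8 and the carboxyl point out of the eleven-membered ring. This is the pattern left by syn H/CO2R addition to a ring alkyne C8≡C9, which makes C7 a propargylic carbinol beside quaternary C6 (alkynyl metal plus non-enolisable aldehyde).
Cuts, in retrosynthetic order: the two ester O–C bonds, the oxirane O, C9–CO2R, and H/I on C8/C9 (back to the alkyne). Then C7–C8 opens the carbocycle to an achiral iodoalkynyl aldehyde, whose chain is cut at C5–C6, C11–C1 and C2–CH3.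
Forward: C2–CH3 (carboalumination), C1–C11 (Negishi coupling), C5–C6 (nitrile alkylation). The carbocycle then closes at C7–C8, and the oxirane is the second and last ring.
Stereochemistry: E-C1=C2 comes from syn carboalumination, C7 from a chiral ligand on chromium, ring-cis C8=C9 from syn hydrozirconation of the cycloalkyne, and C1/C2 from Shi epoxidation with the L-fructose-derived ketone.

Key step: step 8

Assumption: the sense of induction of the ligand L*H, N-[2-(4-isopropyl-4,5-dihydro-1,3-oxazol-2-yl)-6-methylphenyl]methanesulfonamide (CC(C)C1COC(=N1)c1cccc(C)c1NS(C)(=O)=O), is to be fixed on the model pair pivalaldehyde/1-iodohex-1-yne; the enantiomer of this valinol-derived ligand to be used is the one that leaves the Re face of the aldehyde open.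

Step 1
Reactants: 1 5-chloropent-1-yne; 2 trimethylaluminium
Product: 4 (E)-5-chloro-1-iodo-2-methylpent-1-ene, via (E)-alkenyldimethylalane 3 (not isolated)
Conditions: AlMe3 (2 equiv), Cp2ZrCl2 (0.2 equiv), CH2Cl2, 0 °C → rt; then I2, THF, −30 → 0 °C
Reagents that add atoms: trimethylaluminium (2), C[Al](C)C; iodine, II
Why: Zirconium-catalysed (Negishi) carboalumination adds CH3 and Al syn to the terminal alkyne with Al at the terminus, and iodinolysis with retention fixes the E geometry of the future C1=C2 alkene, the primary chloride being inert to AlMe3.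

Step 2
Reactants: 5 4-(trimethylsilyl)but-3-yn-1-ol
Product: 6 (4-iodobut-1-yn-1-yl)trimethylsilane
Conditions: I2, PPh3, imidazole, CH2Cl2, 0 °C → rt
Reagents that add atoms: iodine, II
Why: Appel-type iodination activates the primary alcohol as an alkoxyphosphonium salt that iodide displaces (SN2) without touching the silylalkyne.

Step 3
Reactants: 6 (4-iodobut-1-yn-1-yl)trimethylsilane; 4 (E)-5-chloro-1-iodo-2-methylpent-1-ene
Product: 8 (E)-(9-chloro-6-methylnon-5-en-1-yn-1-yl)trimethylsilane, via alkylzinc iodide 7 (not isolated)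
Conditions: 6, Zn dust, LiCl, THF, rt; then 4, PdCl2(dppf) (3 mol %), THF, rt → 40 °C
Reagents that add atoms: none
Why: Zinc insertion into the primary C–I bond followed by Negishi sp3–sp2 cross-coupling forms C11–C1 with retention of the E geometry, because zerovalent palladium inserts only into the alkenyl C–I bond (not C–Cl) and dppf suppresses β-hydride elimination.

Step 4
Reactants: 8 (E)-(9-chloro-6-methylnon-5-en-1-yn-1-yl)trimethylsilane
Product: 9 (E)-(9-iodo-6-methylnon-5-en-1-yn-1-yl)trimethylsilane
Conditions: NaI, acetone, reflux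
Reagents that add atoms: sodium iodide, [Na+].[I-]
Why: Finkelstein halide exchange (SN2), driven by precipitation of NaCl, turns the spectator chloride into a good alkylating terminus.

Step 5
Reactants: 10 isobutyronitrile; 9 (E)-(9-iodo-6-methylnon-5-en-1-yn-1-yl)trimethylsilane
Product: 12 (E)-2,2,6-trimethyl-11-(trimethylsilyl)undec-6-en-10-ynenitrile, via lithiated isobutyronitrile 11 (not isolated)
Conditions: 10, LiN(i-Pr)2, THF, −78 °C; then 9, −78 °C → rt
Reagents that add atoms: none
Why: SN2 alkylation of a lithiated nitrile, in which the small, strongly nucleophilic anion builds quaternary C6 (bond C5–C6) on a primary iodide and cannot be alkylated a second time.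

Step 6
Reactants: 12 (E)-2,2,6-trimethyl-11-(trimethylsilyl)undec-6-en-10-ynenitrile
Product: 14 (E)-2,2,6-trimethyl-11-(trimethylsilyl)undec-6-en-10-ynal, via N-aluminio imine 13 (not isolated)
Conditions: i-Bu2AlH, CH2Cl2, −78 → 0 °C; then 1 M HCl, 0 °C → rt
Reagents that add atoms: water, O
Why: Partial nitrile reduction with i-Bu2AlH stops at the N-aluminio imine, which takes up no second hydride in the cold and is hydrolysed to the aldehyde, while hydroalumination of the silylalkyne needs much higher temperature.

Step 7
Reactants: 14 (E)-2,2,6-trimethyl-11-(trimethylsilyl)undec-6-en-10-ynal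
Product: 15 (E)-11-iodo-2,2,6-trimethylundec-6-en-10-ynal
Conditions: N-iodosuccinimide (1.2 equiv), AgNO3 (0.2 equiv), DMF, rt, dark
Reagents that add atoms: N-iodosuccinimide, O=C1CCC(=O)N1I
Why: Silver-catalysed iododesilylation exchanges C–Si for a silver acetylide that N-iodosuccinimide iodinates, under neutral conditions that spare the α-quaternary aldehyde and the trisubstituted alkene.

Step 8
Reactants: 15 (E)-11-iodo-2,2,6-trimethylundec-6-en-10-ynal
Product: 18 (1S,6E)-7,11,11-trimethylcycloundec-6-en-2-yn-1-ol, via alkynylchromium complex 16 (not isolated), via chromium alkoxide 17 (not isolated)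
Conditions: CrCl2 (6 equiv), L*H (6.6 equiv, whichever enantiomer gives the 1S alkynol), Et3N (6.6 equiv), NiCl2 (0.05 equiv), degassed THF, rt; 15 added by syringe pump over 12 h (final 2 mM); then H2O
Reagents that add atoms: none
Why: Divalent chromium reduces NiCl2 to zerovalent nickel, which inserts into the C8–I bond and hands the alkynyl group to ligand-bound trivalent chromium (16); this nucleophile adds 1,2 to the C7 aldehyde to give alkoxide 17, which water cleaves to 18. The closest known reaction type is the Nozaki–Hiyama–Kishi alkynylation, established both for closing ω-iodoalkynyl aldehydes to medium-ring cycloalkynols and, with oxazoline–sulfonamide ligands, for enantioselective addition of iodoalkynes to aldehydes. The eleven-membered carbocycle closes through bond C7–C8 in an 11-exo-trig mode (the carbonyl oxygen stays outside the ring), helped by slow addition at millimolar concentration, by the gem-dimethyl group at C6 and by the preset E-alkene, which reduce the rotors of the chain, while a ring of this size bends the alkyne only slightly. C7 is the only new stereocentre and is controlled by the ligand on chromium, which should leave the Re face of the bound aldehyde open and so give the 1S alkynol (S because the alkynyl carbon outranks C6; the spatial arrangement is that of 7R in the target). The step needs ring closure to beat dimerisation and alkyne homocoupling and needs a carbonyl that can only undergo addition: the substrate has one C–I bond, one carbonyl and no α-hydrogen, so enolisation, aldol reaction and epimerisation are excluded, and nickel is kept at trace level to hold back diyne formation.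

Step 9
Reactants: 18 (1S,6E)-7,11,11-trimethylcycloundec-6-en-2-yn-1-ol
Product: 22 (1R,2E,6E)-3-iodo-7,11,11-trimethylcycloundeca-2,6-dien-1-ol, via zirconium alkoxide 19 (not isolated), via C9-alkenylzirconocene 20 (not isolated), via iodoalkenyl zirconium alkoxide 21 (not isolated)
Conditions: Cp2Zr(H)Cl (3 equiv), THF, 0 °C → rt, dark; then I2, THF, −78 → 0 °C; then H2O
Reagents that add atoms: iodine, II
Why: Hydrozirconation–iodinolysis, in which the first equivalent of Cp2Zr(H)Cl turns the hydroxyl into a bulky, non-directing zirconium alkoxide, the next adds H and Zr syn across the ring alkyne with Zr at C9 (next to CH2, away from neopentyl C7, excess reagent equilibrating towards this isomer) so that C7 and C10 end up cis, and iodine replaces Zr with retention; C7 is untouched and changes from S to R only because an alkenyl carbon ranks below C6.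

Step 10
Reactants: 22 (1R,2E,6E)-3-iodo-7,11,11-trimethylcycloundeca-2,6-dien-1-ol
Product: 23 2-(trimethylsilyl)ethyl (1E,3R,8E)-3-hydroxy-4,4,8-trimethylcycloundeca-1,8-diene-1-carboxylate
Conditions: CO (1 atm), Pd(OAc)2 (10 mol %), PPh3 (20 mol %), Et3N, Me3SiCH2CH2OH (10 equiv), DMF, 50 °C
Reagents that add atoms: carbon monoxide, [C-]#[O+]; 2-(trimethylsilyl)ethanol, C[Si](C)(C)CCO
Why: Palladium-catalysed alkoxycarbonylation (oxidative addition of zerovalent palladium to C9–I with retention, CO insertion, alcoholysis) puts the ester on C9, the excess alcohol outrunning transannular acylpalladation of the hindered C1=C2 alkene, and lactonisation being impossible because the acyl group is trans to C7.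

Step 11
Reactants: 23 2-(trimethylsilyl)ethyl (1E,3R,8E)-3-hydroxy-4,4,8-trimethylcycloundeca-1,8-diene-1-carboxylate
Product: 24 2-(trimethylsilyl)ethyl (1E,3R,8E)-3-(benzoyloxy)-4,4,8-trimethylcycloundeca-1,8-diene-1-carboxylate
Conditions: BzCl, Et3N, 4-(dimethylamino)pyridine (0.2 equiv), CH2Cl2, 0 °C → rt
Reagents that add atoms: benzoyl chloride, O=C(Cl)c1ccccc1
Why: Acylation under nucleophilic catalysis (N-benzoylpyridinium transfer) esterifies the hindered but only hydroxyl group without breaking the C7–O bond, so the configuration is retained.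

Step 12
Reactants: 24 2-(trimethylsilyl)ethyl (1E,3R,8E)-3-(benzoyloxy)-4,4,8-trimethylcycloundeca-1,8-diene-1-carboxylate
Product: 25 2-(trimethylsilyl)ethyl (1S,4E,6R,11S)-6-(benzoyloxy)-7,7,11-trimethyl-12-oxabicyclo[9.1.0]dodec-4-ene-4-carboxylate
Conditions: 1,2:4,5-di-O-isopropylidene-β-L-erythro-2,3-hexodiulo-2,6-pyranose (L-fructose-derived Shi ketone, from L-sorbose, 0.3 equiv), Oxone (2 KHSO5·KHSO4·K2SO4), K2CO3, Bu4NHSO4 (cat.), MeCN/CH2(OMe)2/aq. Na2B4O7 buffer, 0 °C
Reagents that add atoms: potassium peroxymonosulfate KHSO5, [K+].[O-]S(=O)(=O)OO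
Why: Shi asymmetric epoxidation, in which the electrophilic chiral dioxirane takes the electron-rich C1=C2 alkene and not the enoate, and through the spiro transition state this ketone (mirror image of the D-fructose ketone that gives R,R-epoxides from E-trisubstituted alkenes) should deliver oxygen to the face giving 1S,2S (ring numbering), both faces being on offer because the E-alkene swings freely through an eleven-membered ring.

Step 13
Reactants: 25 2-(trimethylsilyl)ethyl (1S,4E,6R,11S)-6-(benzoyloxy)-7,7,11-trimethyl-12-oxabicyclo[9.1.0]dodec-4-ene-4-carboxylate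
Product: 27 (1S,4E,6R,11S)-6-(benzoyloxy)-7,7,11-trimethyl-12-oxabicyclo[9.1.0]dodec-4-ene-4-carboxylic acid, via tetrabutylammonium carboxylate 26 (not isolated)
Conditions: Bu4NF (1.5 equiv), THF, 0 °C → rt; then 10 % aq. citric acid, 0 °C
Reagents that add atoms: none
Why: Fluoride-induced fragmentation (β-elimination) of the 2-(trimethylsilyl)ethyl ester releases carboxylate, ethene and Me3SiF under conditions that leave benzoate, oxirane and all three stereocentres untouched, and mild acidification frees the acid.

Compound list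
1 | 5-chloropent-1-yne | C#CCCCCl | starting material
2 | trimethylaluminium | C[Al](C)C | starting material
3 | [(1E)-5-chloro-2-methylpent-1-en-1-yl]dimethylalane | ClCCC/C(C)=C/[Al](C)C | intermediate
4 | (E)-5-chloro-1-iodo-2-methylpent-1-ene | ClCCC/C(C)=C/I | intermediate
5 | 4-(trimethylsilyl)but-3-yn-1-ol | C[Si](C)(C)C#CCCO | starting material
6 | (4-iodobut-1-yn-1-yl)trimethylsilane | C[Si](C)(C)C#CCCI | intermediate
7 | [4-(trimethylsilyl)but-3-yn-1-yl]zinc iodide | C[Si](C)(C)C#CCC[Zn]I | intermediate
8 | (E)-(9-chloro-6-methylnon-5-en-1-yn-1-yl)trimethylsilane | ClCCC/C(C)=C/CCC#C[Si](C)(C)C | intermediate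
9 | (E)-(9-iodo-6-methylnon-5-en-1-yn-1-yl)trimethylsilane | ICCC/C(C)=C/CCC#C[Si](C)(C)C | intermediate
10 | isobutyronitrile (2-methylpropanenitrile) | CC(C)C#N | starting material
11 | lithiated isobutyronitrile (drawn as the N-lithio ketenimine) | [Li]N=C=C(C)C | intermediate
12 | (E)-2,2,6-trimethyl-11-(trimethylsilyl)undec-6-en-10-ynenitrile | N#CC(C)(C)CCC/C(C)=C/CCC#C[Si](C)(C)C | intermediate
13 | N-(diisobutylaluminio) imine of aldehyde 14 | CC(C)C[Al](CC(C)C)N=CC(C)(C)CCC/C(C)=C/CCC#C[Si](C)(C)C | intermediate
14 | (E)-2,2,6-trimethyl-11-(trimethylsilyl)undec-6-en-10-ynal | O=CC(C)(C)CCC/C(C)=C/CCC#C[Si](C)(C)C | intermediate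
15 | (E)-11-iodo-2,2,6-trimethylundec-6-en-10-ynal (achiral precursor of the key step) | O=CC(C)(C)CCC/C(C)=C/CCC#CI | intermediate
16 | alkynyl(chloro)(sulfonamidato)chromium complex from 15 (trivalent chromium; oxazoline N→Cr contact and THF not drawn; the SMILES of L*H, 16 and 17 omit the configuration of the ligand) | O=CC(C)(C)CCC/C(C)=C/CCC#C[Cr](Cl)N(c1c(C)cccc1C1=NC(C(C)C)CO1)S(C)(=O)=O | intermediate
17 | chloro(sulfonamidato)chromium alkoxide of 18 (trivalent chromium) | CC1(C)CCC/C(C)=C/CCC#C[C@H]1O[Cr](Cl)N(c2c(C)cccc2C2=NC(C(C)C)CO2)S(C)(=O)=O | intermediate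
18 | (1S,6E)-7,11,11-trimethylcycloundec-6-en-2-yn-1-ol (product of the key step) | CC1(C)CCC/C(C)=C/CCC#C[C@H]1O | intermediate
19 | chlorozirconocene alkoxide of 18 (Cp drawn σ-bonded) | CC1(C)CCC/C(C)=C/CCC#C[C@H]1O[Zr](Cl)(C2C=CC=C2)C2C=CC=C2 | intermediate
20 | C9-alkenyl chlorozirconocene of alkoxide 19 (H-8 and Zr syn; Cp drawn σ-bonded) | CC1(C)CCC/C(C)=C/CC/C([Zr](Cl)(C2C=CC=C2)C2C=CC=C2)=C\[C@H]1O[Zr](Cl)(C2C=CC=C2)C2C=CC=C2 | intermediate
21 | chlorozirconocene alkoxide of 22 | CC1(C)CCC/C(C)=C/CC/C(I)=C\[C@H]1O[Zr](Cl)(C2C=CC=C2)C2C=CC=C2 | intermediate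
22 | (1R,2E,6E)-3-iodo-7,11,11-trimethylcycloundeca-2,6-dien-1-ol | CC1(C)CCC/C(C)=C/CC/C(I)=C\[C@H]1O | intermediate
23 | 2-(trimethylsilyl)ethyl (1E,3R,8E)-3-hydroxy-4,4,8-trimethylcycloundeca-1,8-diene-1-carboxylate | CC1(C)CCC/C(C)=C/CC/C(C(=O)OCC[Si](C)(C)C)=C\[C@H]1O | intermediate
24 | 2-(trimethylsilyl)ethyl (1E,3R,8E)-3-(benzoyloxy)-4,4,8-trimethylcycloundeca-1,8-diene-1-carboxylate | CC1(C)CCC/C(C)=C/CC/C(C(=O)OCC[Si](C)(C)C)=C\[C@H]1OC(=O)c1ccccc1 | intermediate
25 | 2-(trimethylsilyl)ethyl (1S,4E,6R,11S)-6-(benzoyloxy)-7,7,11-trimethyl-12-oxabicyclo[9.1.0]dodec-4-ene-4-carboxylate | CC1(C)CCC[C@]2(C)O[C@H]2CC/C(C(=O)OCC[Si](C)(C)C)=C\[C@H]1OC(=O)c1ccccc1 | intermediate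
26 | tetrabutylammonium salt of 27 | CC1(C)CCC[C@]2(C)O[C@H]2CC/C(C(=O)[O-])=C\[C@H]1OC(=O)c1ccccc1.CCCC[N+](CCCC)(CCCC)CCCC | intermediate
27 | (1S,4E,6R,11S)-6-(benzoyloxy)-7,7,11-trimethyl-12-oxabicyclo[9.1.0]dodec-4-ene-4-carboxylic acid (CNP0377917.2) | CC1(C)CCC[C@]2(C)O[C@H]2CC/C(C(=O)O)=C\[C@H]1OC(=O)c1ccccc1 | target

Total step count: 13. Longest linear sequence: 12 steps (steps 1 and 3–13, from 5-chloropent-1-yne); step 2 is a one-step side branch.

Steps most likely to fail

Step 8. The likely failure is weak enantiofacial discrimination at the hindered aldehyde in the very dilute, ligand-loaded medium. The fallback takes the stereochemical task away from the C–C bond formation. It sets out from 18 as obtained, whatever its enantiomeric purity (the closure may then be run without L*H), and comes back at 18. Oxidation with Dess–Martin periodinane (NaHCO3, CH2Cl2, 0 °C) should give the ynone (6E)-7,11,11-trimethylcycloundec-6-en-2-yn-1-one F1. Noyori asymmetric transfer hydrogenation with RuCl(p-cymene)[(S,S)-TsDPEN] in i-PrOH should then return (S)-18. Alkynyl ketones are a privileged substrate class for this catalyst, and the alkynyl and tert-alkyl flanks of F1 differ as much as two ketone substituents can.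

Step 12. The likely failure is poor facial selectivity, because the conformational preference of the ring set by C7 may work against the catalyst. The fallback gives up catalyst control in favour of separation and recycling. It sets out from 24 and comes back at 25. m-Chloroperbenzoic acid (NaHCO3, CH2Cl2, 0 °C) should attack only the electron-rich alkene from the ring periphery. This should give 25 together with its oxirane diastereomer 2-(trimethylsilyl)ethyl (1R,4E,6R,11R)-6-(benzoyloxy)-7,7,11-trimethyl-12-oxabicyclo[9.1.0]dodec-4-ene-4-carboxylate F5. The two differ in their relation to C7 and should be separable by chromatography. F5 is returned to 24 by stereospecific deoxygenation with dimethyl diazomalonate and catalytic Rh2(OAc)4 (toluene, reflux), which keeps the E geometry, and is then resubmitted.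

Step 9. The likely failure is erosion of regioselectivity, through delivery of zirconium to C8 under the influence of the metal alkoxide, or sluggish addition next to it. The fallback replaces the alkoxide by an inert bulky silyl ether, so that sterics alone decide. It sets out from 18 and comes back at 22. Et3SiOTf/2,6-lutidine (CH2Cl2, −78 °C) should give triethyl{[(1S,6E)-7,11,11-trimethylcycloundec-6-en-2-yn-1-yl]oxy}silane F2. Cp2Zr(H)Cl (2 equiv, THF, rt) should add to it to give the C9-alkenyl chlorozirconocene F3. Iodine should convert this into triethyl{[(1R,2E,6E)-3-iodo-7,11,11-trimethylcycloundeca-2,6-dien-1-yl]oxy}silane F4, and HF·pyridine (THF, 0 °C) should unmask 22.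

Further compounds
F1 | step 8 | (6E)-7,11,11-trimethylcycloundec-6-en-2-yn-1-one | CC1(C)CCC/C(C)=C/CCC#CC1=O
F2 | step 9 | triethyl{[(1S,6E)-7,11,11-trimethylcycloundec-6-en-2-yn-1-yl]oxy}silane | CC1(C)CCC/C(C)=C/CCC#C[C@H]1O[Si](CC)(CC)CC
F3 | step 9 | C9-alkenyl chlorozirconocene from F2 (Cp drawn σ-bonded) | CC1(C)CCC/C(C)=C/CC/C([Zr](Cl)(C2C=CC=C2)C2C=CC=C2)=C\[C@H]1O[Si](CC)(CC)CC
F4 | step 9 | triethyl{[(1R,2E,6E)-3-iodo-7,11,11-trimethylcycloundeca-2,6-dien-1-yl]oxy}silane | CC1(C)CCC/C(C)=C/CC/C(I)=C\[C@H]1O[Si](CC)(CC)CC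
F5 | step 12 | 2-(trimethylsilyl)ethyl (1R,4E,6R,11R)-6-(benzoyloxy)-7,7,11-trimethyl-12-oxabicyclo[9.1.0]dodec-4-ene-4-carboxylate | CC1(C)CCC[C@@]2(C)O[C@@H]2CC/C(C(=O)OCC[Si](C)(C)C)=C\[C@H]1OC(=O)c1ccccc1
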